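(The readings stem from a simulated flask for an exercise; noise was put on by code.)

Set two clocks against each other: one fills X, the other empties it. We reckon in fractions of the Q charged.

| flask | Q | D | remark | time |
|---|---|---|---|---|
| west | 0.050 M | 0.20 M | run made earlier |  |
| flask | 0.050 M | 0.100 M |  | 15 min |

- west (time / s: X / %, Z / %): 20.0: 37.8, 2.8; 40.0: 48.2, 7.2; 50.0: 51.7, 11.2; 80.0: 47.5, 21.4; 90.0: 45.7, 22.8

(readings scatter by 1 percentage point)

- what was read earlier has a scatter of 1 percentage point, one standard deviation

1. the best time, 15 min at the latest, for X
2. the amount of X, in percent of the Q charged, at that time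

The fill time is the time constant of the fall of Q, with D held at its charge (pseudo-first-order). Counting as Q whatever X and Z do not hold at 20.0 s, the west run gives 38.4 s. We scale it by the charge of D, so this flask gets 76.8 s.

The drain time is the lifetime of X, which we take to be free of D. At the west peak, read near 50.0 s at 51.7 %, filling balances draining, and that gives 73.0 s.

We call 0.951 the race ratio, drain time over fill time. Integrating the two first-order steps in closed form puts our peak at 1.25 min, with 35.9 % as X. But D is charged at twice Q, and we expect it to fall as Q reacts, which this reckoning ignores.

The forecast gives 1.4 min and 33 %, later and lower than ours, on its own grounds: “equilibrium reaches only about 41% X”.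

The flask gives 1.26 min and 35.7 %.

    Q + D → X + G (k = 0.142 M⁻¹ s⁻¹)
    X → Z (k = 0.00631 s⁻¹)
    X → J (k = 0.00534 s⁻¹)
    D → E (k = 1.30 × 10⁻⁵ s⁻¹)

At that time this flask still holds 70.6 % of its D, so our race ratio, taken at the D present, is 0.671. In the neighbour flask with 0.25 M of D, the ratio grows with the charge to 2.38. The closed form then gives 53.3 % as X, and that flask reaches 55.6 %.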